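## Retrosynthetic overview

1. Every carbon of the target comes from benzyl benzoate 1, the accepted biogenetic precursor of this family, plus one benzoyl group; no C–C bond is made.
2. Key disconnection: the cyclohexene ring is not built but uncovered from the benzyl ring of 1 by enzymatic dearomatising cis-dioxygenation, giving dienediol 2 and setting C5, C6 and the absolute configuration in one step.
3. O5–benzoyl disconnection: benzoyl chloride 3 on the distal hydroxyl of 2 gives dienyl benzoate 4.
4. C3/C4 cis-diol disconnection: oxygenation of the remaining diene of 4 from the face opposite to O5/O6, through osmate ester 5, gives target 6.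
5. Ring order: arene ring of 1 → cyclohexadiene (step 1) → cyclohexene (step 3). The only ring closed on the way is the transient five-membered osmate ester 5; both phenyl rings are carried through unchanged.

Numbering (as in the target): C1 carries C7 (the CH2OBz carbon), C2 is the olefinic CH, C3–C6 carry O3–O6. The target is 3R,4R,5R,6R, with O3/O4 on one face and O5/O6 on the other.

Assumption: the presumed biosynthesis is the arene-oxygenase pathway usually drawn for these benzoylated cyclohexenes, in which benzyl benzoate is dearomatised by enzymatic oxygenation of its benzyl ring and the diene left behind is oxygenated from the opposite face.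

## Route

Step 1
Reactants: 1 benzyl benzoate
Product: 2 [(5S,6R)-5,6-dihydroxycyclohexa-1,3-dien-1-yl]methyl benzoate
Conditions: E. coli JM109(pDTG601A) whole cells (toluene dioxygenase), IPTG, glucose, air, KH2PO4/K2HPO4 pH 7.2, 1 dosed in liquid paraffin, 30 °C
Reagents that add atoms: dioxygen, O=O
Why: Proposed new method: benzyl benzoate is not a reported substrate, but its benzyl ring is a toluene-type alkylbenzene that should bind in the hydrophobic pocket of toluene dioxygenase as toluene, (2-bromoethyl)benzene or biphenyl do, while the benzoyl ring carries an ester far larger than the small alkyl esters (methyl, ethyl, allyl, propargyl) known to be turned over, so the Rieske non-heme iron centre (O2 activated with NADH, regenerated from glucose) should add both oxygen atoms suprafacially to the ortho and meta carbons of the benzyl ring only; the closest known reaction type is the enzymatic arene cis-dihydroxylation of monosubstituted benzenes, whose invariant facial selectivity sets C6 as R and C5 as S and with them the absolute configuration of the whole route.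

Step 2
Reactants: 2 [(5S,6R)-5,6-dihydroxycyclohexa-1,3-dien-1-yl]methyl benzoate, 3 benzoyl chloride
Product: 4 (1S,6R)-5-[(benzoyloxy)methyl]-6-hydroxycyclohexa-2,4-dien-1-yl benzoate
Conditions: 3 (1.05 equiv), 2,4,6-collidine (3 equiv), CH2Cl2, −40 → −20 °C
Reagents that add atoms: benzoyl chloride, O=C(Cl)c1ccccc1
Why: Sterically controlled O-acylation with an acid chloride (Einhorn-type), in which the distal O5–H next to the olefinic CH reacts faster than O6–H, which is flanked by the fully substituted C1 and its CH2OBz arm (the same bias that governs distal silylation of arene cis-dihydrodiols), while the hindered base and low temperature suppress acyl migration and loss of benzoic acid to the phenol; no stereocentre is touched.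

Step 3
Reactants: 4 (1S,6R)-5-[(benzoyloxy)methyl]-6-hydroxycyclohexa-2,4-dien-1-yl benzoate
Product: 6 [(3R,4R,5R,6R)-5-(benzoyloxy)-3,4,6-trihydroxycyclohex-1-en-1-yl]methyl benzoate, via cyclic osmate ester 5 (not isolated)
Conditions: OsO4 (3 mol%), NMO (1.1 equiv), acetone–aq. NaH2PO4/Na2HPO4 pH 6.5 (4:1), 0 °C
Reagents that add atoms: osmium tetroxide, O=[Os](=O)(=O)=O; N-methylmorpholine N-oxide, C[N+]1([O-])CCOCC1; water, O
Why: Upjohn dihydroxylation, in which OsO4 adds suprafacially in a [3+2] sense to the disubstituted C3=C4 bond (C1=C2 is trisubstituted, flanked by C7 and O6 and deactivated by two allylic oxygens) from the face opposite to the allylic benzoate (Kishi's rule), and hydrolysis of osmate ester 5 with retention gives the 3R,4R cis-diol anti to O5/O6.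

## Compound list

1 | benzyl benzoate | O=C(OCc1ccccc1)c1ccccc1 | starting material
2 | [(5S,6R)-5,6-dihydroxycyclohexa-1,3-dien-1-yl]methyl benzoate (cis-diol, both hydroxyls on the same face) | O=C(OCC1=CC=C[C@H](O)[C@@H]1O)c1ccccc1 | intermediate
3 | benzoyl chloride | O=C(Cl)c1ccccc1 | starting material
4 | (1S,6R)-5-[(benzoyloxy)methyl]-6-hydroxycyclohexa-2,4-dien-1-yl benzoate (2 benzoylated at the distal O5) | O=C(OCC1=CC=C[C@H](OC(=O)c2ccccc2)[C@@H]1O)c1ccccc1 | intermediate
5 | cyclic osmate ester of 4: an OsO2 unit (hexavalent osmium) bridges O3 and O4, both C–O bonds on the face opposite to the C5 benzoate and C6 hydroxyl | O=C(OCC1=C[C@H]2O[Os](=O)(=O)O[C@H]2[C@H](OC(=O)c2ccccc2)[C@@H]1O)c1ccccc1 | intermediate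
6 | [(3R,4R,5R,6R)-5-(benzoyloxy)-3,4,6-trihydroxycyclohex-1-en-1-yl]methyl benzoate | O=C(OCC1=C[C@@H](O)[C@@H](O)[C@H](OC(=O)c2ccccc2)[C@@H]1O)c1ccccc1 | target

## Step count and risks

Total steps: 3. Longest linear sequence: 3 steps (1 → 2 → 4 → 6).

All three steps carry risk; in order of likelihood to fail: step 1, step 3, step 2. The fallbacks are given in step order.

**Step 1.** The cells may not take up or turn over 1, or may oxidise the benzoyl ring or the benzylic CH2. The fallback sets out from 3 and comes back to the route at 2. It carries C7 at the acid oxidation level in a substrate the enzyme is known to accept. Compound 3 is ethanolysed (EtOH, pyridine, 0 °C) to ethyl benzoate F1, which is also sold as such. The same recombinant strain converts it into ethyl (5S,6R)-5,6-dihydroxycyclohexa-1,3-diene-1-carboxylate F2. iBu2AlH (4.5 equiv, THF, −78 → 0 °C) reduces the ester without touching the diene and gives (1S,2R)-3-(hydroxymethyl)cyclohexa-3,5-diene-1,2-diol F3. Finally 3 (1.0 equiv, collidine, CH2Cl2, −78 °C) acylates the primary hydroxyl to give 2.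

**Step 2.** O6 acylation, double acylation, O5→O6 migration or aromatisation may erode the yield. The fallback sets out from 2 and comes back at 4. It fixes the regiochemistry with orthogonal silyl groups instead of relative acylation rates.
- Et3SiCl (1.05 equiv, imidazole, DMF, −40 °C) silylates the distal O5 to give [(5S,6R)-6-hydroxy-5-(triethylsilyloxy)cyclohexa-1,3-dien-1-yl]methyl benzoate F4.
- tBuMe2SiOTf/2,6-lutidine (CH2Cl2, −78 °C) caps O6 to give [(5S,6R)-6-(tert-butyldimethylsilyloxy)-5-(triethylsilyloxy)cyclohexa-1,3-dien-1-yl]methyl benzoate F5.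
- PPTS in MeOH–CH2Cl2 at 0 °C removes only the triethylsilyl group to give [(5S,6R)-6-(tert-butyldimethylsilyloxy)-5-hydroxycyclohexa-1,3-dien-1-yl]methyl benzoate F6.
- 3 with pyridine and DMAP benzoylates the single free hydroxyl to give (1S,6R)-5-[(benzoyloxy)methyl]-6-(tert-butyldimethylsilyloxy)cyclohexa-2,4-dien-1-yl benzoate F7.
- HF·pyridine (THF–pyridine, 0 °C) removes the remaining silyl group to give 4.

**Step 3.** OsO4 may also attack C1=C2, over-oxidise 6, or the benzoate may migrate. The fallback sets out from 3 and comes back at 6. It switches off the proximal double bond with a halogen and adds C7 afterwards by cross-coupling.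
- 3 (1.05 equiv, collidine, CH2Cl2, −40 °C) benzoylates the distal hydroxyl of (1S,2S)-3-bromocyclohexa-3,5-diene-1,2-diol F8 (commercial; the toluene dioxygenase metabolite of bromobenzene) to give (1S,6S)-5-bromo-6-hydroxycyclohexa-2,4-dien-1-yl benzoate F9.
- OsO4/NMO attacks only the non-brominated double bond, anti to the benzoate, and gives (1S,2S,5R,6R)-3-bromo-2,5,6-trihydroxycyclohex-3-en-1-yl benzoate F10.
- Stille coupling with Bu3SnCH2OH (Pd(PPh3)4, dioxane, 90 °C) gives (1R,2R,5R,6R)-2,5,6-trihydroxy-3-(hydroxymethyl)cyclohex-3-en-1-yl benzoate F11.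
- 3 (1.0 equiv, collidine, CH2Cl2, −40 °C) acylates the primary allylic hydroxyl to give 6.

## Further compounds

F1 | step 1 | ethyl benzoate | CCOC(=O)c1ccccc1
F2 | step 1 | ethyl (5S,6R)-5,6-dihydroxycyclohexa-1,3-diene-1-carboxylate | CCOC(=O)C1=CC=C[C@H](O)[C@@H]1O
F3 | step 1 | (1S,2R)-3-(hydroxymethyl)cyclohexa-3,5-diene-1,2-diol | OCC1=CC=C[C@H](O)[C@@H]1O
F4 | step 2 | [(5S,6R)-6-hydroxy-5-(triethylsilyloxy)cyclohexa-1,3-dien-1-yl]methyl benzoate | O=C(OCC1=CC=C[C@H](O[Si](CC)(CC)CC)[C@@H]1O)c1ccccc1
F5 | step 2 | [(5S,6R)-6-(tert-butyldimethylsilyloxy)-5-(triethylsilyloxy)cyclohexa-1,3-dien-1-yl]methyl benzoate | O=C(OCC1=CC=C[C@H](O[Si](CC)(CC)CC)[C@@H]1O[Si](C)(C)C(C)(C)C)c1ccccc1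
F6 | step 2 | [(5S,6R)-6-(tert-butyldimethylsilyloxy)-5-hydroxycyclohexa-1,3-dien-1-yl]methyl benzoate | O=C(OCC1=CC=C[C@H](O)[C@@H]1O[Si](C)(C)C(C)(C)C)c1ccccc1
F7 | step 2 | (1S,6R)-5-[(benzoyloxy)methyl]-6-(tert-butyldimethylsilyloxy)cyclohexa-2,4-dien-1-yl benzoate | O=C(OCC1=CC=C[C@H](OC(=O)c2ccccc2)[C@@H]1O[Si](C)(C)C(C)(C)C)c1ccccc1
F8 | step 3 | (1S,2S)-3-bromocyclohexa-3,5-diene-1,2-diol | BrC1=CC=C[C@H](O)[C@@H]1O
F9 | step 3 | (1S,6S)-5-bromo-6-hydroxycyclohexa-2,4-dien-1-yl benzoate | BrC1=CC=C[C@H](OC(=O)c2ccccc2)[C@@H]1O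
F10 | step 3 | (1S,2S,5R,6R)-3-bromo-2,5,6-trihydroxycyclohex-3-en-1-yl benzoate | BrC1=C[C@@H](O)[C@@H](O)[C@H](OC(=O)c2ccccc2)[C@@H]1O
F11 | step 3 | (1R,2R,5R,6R)-2,5,6-trihydroxy-3-(hydroxymethyl)cyclohex-3-en-1-yl benzoate | OCC1=C[C@@H](O)[C@@H](O)[C@H](OC(=O)c2ccccc2)[C@@H]1O
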